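Assumption: aryl tert-butyldimethylsilyl ethers are taken to be cleaved by carbonate in methanol and to migrate from an ortho oxygen to a neighbouring benzylic lithium alkoxide on warming. The alkyne is therefore built without protic base and the alkoxide is quenched cold.

## Structural features

The target is a flavone in which ring A, a benzo ring with hydroxyls at C5 and C7, is fused through C4a and C8a to the 4-pyranone ring C (O1, C2, C3, C4), and C2 carries the 3,4-dihydroxyphenyl ring B. C3 carries a one-carbon arm, C11, whose oxygen is etherified with a 3-methylbut-2-enyl (prenyl) group. There is no stereocentre, so no stereocentres stand next to each other, and the prenyl alkene has two identical methyl groups and no geometry to control. The fragile parts are the prenyl ether (allylic, easily ionised, alkene open to HX addition, hydrogenation and quinone oxidants), the C11–O bond (vinylogously activated by O1 through C2=C3) and the four phenols, of which the ring B catechol is air-sensitive as its anion. These exclude acidic, hydrogenolytic and oxidative deprotection at the end and point to fluoride-labile silyl ethers on every oxygen. The real difficulty is the fully substituted C2=C3 bond: C3 must receive C11 already at the ether oxidation level, next to a C2 that carries both ring B and O1, without later redox or substitution chemistry on a finished flavone. The key step treats C4–C3–C2 as an ynone that has taken up a nucleophile at the beta carbon C2 and a carbon electrophile at the alpha carbon C3; iodide holds the place of O1, and because the 2,4,6-trioxygenated ring A is symmetric, either ortho oxygen closes ring C to the same product.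

## Logic of the disconnections

From 14, the O1–C2 bond and the five O–H bonds are cut first. With iodide in the place of O1 at C2 and silyl groups on all five oxygens this gives 13. Cutting C3–C11 of 13 leads to 12 and 11, and removing Me3SiI from 12 leads to 8. The reason for cutting here is that C2 and C3 become the two carbons of one alkyne, so the whole substitution pattern of ring C comes from a single addition across a triple bond, and ring closure and deprotection cost no separate step. The gain is that 14 is reduced to a diaryl ynone with a symmetric ring A plus a small ether electrophile, with nothing left to do afterwards. The forward step must meet three demands: C3 of 12, not oxygen, has to take the cation derived from 11; the prenyl ether of 13 must survive the Lewis acids present; and surplus 11 must be destroyed before fluoride frees any phenoxide.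

8 is taken back to 7 by lowering the oxidation level at C4, and 7 is cut at C4–C3 into 5 and 6. This is the only bond that joins the two aryl halves, and cutting it gives two pieces of similar size, each derived from a benzaldehyde. The forward step needs a nucleophile slim enough for a carbonyl flanked by two silyloxy groups, a quench cold enough that no silyl group moves from an ortho oxygen to the new alkoxide, and an oxidant neutral enough for five aryl silyl ethers.

6 is traced to 3, and 3 is cut at its C2=C3 double bond to 2 and a one-carbon reagent; removing the silyl groups from 2 gives 1. C2 is thus the aldehyde carbon of 1 and C3 comes from the one-carbon reagent. Choosing 3 rather than a terminal alkyne lets 6 be generated and used in the same flask as the addition to 5. The homologation must not use carbonate or alkoxide in methanol, which would strip the silyl ethers para and meta to the formyl group.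

5 is cut at its three O–Si bonds to 4. The only demand is that the two hydrogen-bonded ortho hydroxyls are silylated completely.

11 is cut at C11–Cl to 10, and 10 at its two C11–O bonds to two molecules of 9 and a methylene dihalide. This replaces the classical alcohol/formaldehyde/HCl preparation, which would expose the trisubstituted alkene and the allylic C–O bond of 9 to strong acid. The forward steps must be base-mediated for 10, must bring two molecules of 9 onto the one methylene carbon, and must be free of mineral acid for 11.

## Other disconnections considered

Alternative 1: The cut is C2–C1' and C3–C11 on an intact chromone, 5,7-bis(tert-butyldimethylsilyloxy)chromone A1.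
- Forward key step: the aryl Grignard reagent A2 would add to C2 under CuBr·SMe2 and Me3SiCl, and the silyl enol ether formed would be alkylated at C3 by 11 with ZnBr2 in the same flask, giving the trans flavanone A3.
- In favour: ring C is already closed, so the question of 5-exo against 6-endo closure never arises. The C3–C11 bond is made by alkoxymethylation of an ordinary silyl enol ether, which is closer to established practice than alkylation of an iodo allenyl silyl ether; on this point the alternative is the better. Both plans use 11 in the same way, so they are equal there.
- Against: A3 is at the flavanone oxidation level, so C2–C3 must still be dehydrogenated. The usual means (quinone oxidants, iodine in hot DMSO, bromination–elimination) endanger the prenyl ether and its alkene. The beta-alkoxy ketone of A3 can also lose prenyl alcohol 9 by E1cB elimination or open ring C by retro-oxa-Michael reaction under base. Two stereocentres are set only to be destroyed, and the conjugate addition has to overcome the peri silyloxy group at C5 and the donor at C7, which make A1 a reluctant acceptor.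
- Comparison: structurally the same two substituent bonds are made, but at the wrong oxidation level. Mechanistically the enolate alkylation is the safer event and the later redox correction the less safe one, whereas in the chosen plan the departure of iodide delivers the enone directly. In step count the alternative needs dehydrogenation and desilylation after its key step against none, and A1 and A2 each need about two steps, so the total is expected to be equal or one to two steps longer.

Alternative 2: The cut takes C4 out as carbon monoxide A6 and breaks C4a–C4, C4–C3 and O1–C2.
- Forward key step: the iodophenol A4, A6 and the arylacetylene A5 would combine under PdCl2(PPh3)2 in diethylamine. Oxidative addition to zerovalent palladium, CO insertion, alkynylation and amine-assisted 6-endo ring closure in the same flask would give the tetrasilylated flavone A7.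
- In favour: three bonds of ring C form in one catalytic operation, and the hindered aldehyde addition and the alcohol oxidation of the chosen route are avoided. The amine is expected to steer closure toward the flavone. In ring construction the alternative is at least the equal of the chosen plan, and in convergency it is the better.
- Against: A7 carries hydrogen at C3, so C3–C11 must be installed on a finished flavone by halogenation, metalation and alkylation with 11 or by a cross-coupling, followed by desilylation; that is about three steps after the key step. A4 needs one free and two silylated hydroxyls on a symmetric iodophloroglucinol, which means statistical or indirect protection. The doubly ortho-substituted, electron-rich aryl iodide is a slow partner, and a toxic gas must be handled.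
- Comparison: the chosen plan places the C3 substituent and the leaving group for ring closure in the same operation, which is the structural advantage that Alternative 2 lacks. Alternative 2 has the better precedent for the ring closure itself. In step count it is expected to be one to three steps longer.

Alternative 3: The cut is C4–C4a and O1–C2, with ring A taken as phloroglucinol A8.
- Forward key step: A8 and the alpha-methyl aroylacetic ester A9 would be heated without solvent at about 250 °C; C-acylation and cyclodehydration give the 3-methylflavone A10.
- In favour: this is the shortest and cheapest way to the ring system, C3 already carries one carbon, the symmetry of A8 removes any regiochemical question on ring A, and neither protecting groups on ring A nor metals are needed. On cost and on the number of steps to the flavone core the alternative is the better.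
- Against: C11 arrives as a methyl group and must be raised to the ether level, by radical bromination after masking the phenols and then etherification with 9; ring halogenation of the electron-rich rings A and B competes. The ring B methyl ethers must finally be cleaved by a strong Lewis acid or nucleophile, conditions under which the prenyl ether and the activated C11–O bond are not expected to survive. Fluoride-labile groups cannot be substituted because they would not tolerate the fusion temperature. Closure in the coumarin sense is the competing mode of the condensation.
- Comparison: structurally the alternative leaves the hardest part, C11 at the right oxidation level with its prenyl ether, to a late stage that conflicts with the final deprotection, whereas the chosen plan brings C11 in as the finished ether. Mechanistically its key step is simpler and proven in type. In step count it looks shorter on paper but has no workable endgame for this target.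

Key step: step 8

## Route

Step 1
Reactants: 1 3,4-dihydroxybenzaldehyde
Product: 2 3,4-bis(tert-butyldimethylsilyloxy)benzaldehyde
Conditions: TBSCl (2.4 equiv), imidazole (5 equiv), DMF, rt
Reagents that add atoms: tert-butyldimethylsilyl chloride, CC(C)(C)[Si](C)(C)Cl
Why: Standard imidazole-promoted silylation of both catechol hydroxyls; the aldehyde is untouched.

Step 2
Reactants: 2 3,4-bis(tert-butyldimethylsilyloxy)benzaldehyde
Product: 3 4-(2,2-dibromovinyl)-1,2-bis(tert-butyldimethylsilyloxy)benzene
Conditions: CBr4 (2 equiv), PPh3 (2 equiv), Zn dust (2 equiv), CH2Cl2, rt; then 2, rt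
Reagents that add atoms: carbon tetrabromide, BrC(Br)(Br)Br
Why: First stage of the Corey–Fuchs homologation (Wittig-type reaction of the dibromomethylene ylide); the neutral, aprotic medium keeps the aryl silyl ethers, which a carbonate/methanol diazophosphonate homologation would cleave.

Step 3
Reactants: 4 2,4,6-trihydroxybenzaldehyde
Product: 5 2,4,6-tris(tert-butyldimethylsilyloxy)benzaldehyde
Conditions: TBSCl (4 equiv), imidazole (8 equiv), DMF, rt → 40 °C; chromatography on Et3N-deactivated silica
Reagents that add atoms: tert-butyldimethylsilyl chloride, CC(C)(C)[Si](C)(C)Cl
Why: Exhaustive phenol silylation; the two hydrogen-bonded ortho hydroxyls react more slowly than the para one, hence the excess reagent and gentle warming.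

Step 4
Reactants: 3 4-(2,2-dibromovinyl)-1,2-bis(tert-butyldimethylsilyloxy)benzene; 5 2,4,6-tris(tert-butyldimethylsilyloxy)benzaldehyde
Product: 7 3-[3,4-bis(tert-butyldimethylsilyloxy)phenyl]-1-[2,4,6-tris(tert-butyldimethylsilyloxy)phenyl]prop-2-yn-1-ol (racemic), via lithium arylacetylide 6 (not isolated)
Conditions: 3 (1.2 equiv), n-BuLi (2.4 equiv), THF, −78 → 0 °C; −78 °C, 5 (1.0 equiv); AcOH in THF at −78 °C
Reagents that add atoms: none
Why: Second stage of the Corey–Fuchs reaction (bromine–lithium exchange, Fritsch–Buttenberg–Wiechell rearrangement, deprotonation) gives 6, which as a rod-shaped nucleophile should add 1,2 to the doubly flanked aldehyde. Protonation at −78 °C prevents O-to-O silyl migration from an ortho oxygen to the alkoxide. The new carbinol centre is racemic and is removed in step 5.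

Step 5
Reactants: 7 3-[3,4-bis(tert-butyldimethylsilyloxy)phenyl]-1-[2,4,6-tris(tert-butyldimethylsilyloxy)phenyl]prop-2-yn-1-ol
Product: 8 3-[3,4-bis(tert-butyldimethylsilyloxy)phenyl]-1-[2,4,6-tris(tert-butyldimethylsilyloxy)phenyl]prop-2-yn-1-one
Conditions: activated MnO2 (15 equiv), CH2Cl2, rt
Reagents that add atoms: none
Why: MnO2 oxidation of a benzylic, propargylic alcohol; the neutral heterogeneous oxidant leaves the aryl silyl ethers and the alkyne alone.

Step 6
Reactants: 9 prenyl alcohol (3-methylbut-2-en-1-ol), two molecules for each molecule of 10
Product: 10 bis(3-methylbut-2-enyloxy)methane (diprenyl formal)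
Conditions: 9 (2.0 equiv), NaH (2.1 equiv), THF, 0 °C; CH2Br2 (1.0 equiv), n-Bu4NI (5 mol %), 0 → 50 °C
Reagents that add atoms: dibromomethane, BrCBr; second molecule of 3-methylbut-2-en-1-ol (9), CC(C)=CCO
Why: Double Williamson etherification in which two molecules of the sodium alkoxide of 9 displace both bromides of CH2Br2; the intermediate bromomethyl ether is far more reactive than CH2Br2 and is taken on to the formal by the second alkoxide. Basic conditions avoid ionisation of the allylic C–O bond.

Step 7
Reactants: 10 bis(3-methylbut-2-enyloxy)methane
Product: 11 prenyl chloromethyl ether (1-(chloromethoxy)-3-methylbut-2-ene)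
Conditions: AcCl (0.98 equiv), Zn(OAc)2 (0.01 mol %), CH2Cl2, 0 °C → rt; used as a titrated solution
Reagents that add atoms: acetyl chloride, CC(=O)Cl
Why: Zn(OAc)2-catalysed acetal–acyl chloride exchange gives the alpha-chloro ether without free HCl, so the trisubstituted alkene is not hydrochlorinated. The equimolar prenyl acetate is carried along, and the alkylating agent is never handled neat.

Step 8
Reactants: 8 3-[3,4-bis(tert-butyldimethylsilyloxy)phenyl]-1-[2,4,6-tris(tert-butyldimethylsilyloxy)phenyl]prop-2-yn-1-one; 11 prenyl chloromethyl ether
Product: 14 ophioglonol prenyl ether (2-(3,4-dihydroxyphenyl)-5,7-dihydroxy-3-[(3-methylbut-2-enyloxy)methyl]chromen-4-one), via iodo allenyl silyl ether 12 (not isolated), via beta-iodo enone 13 (not isolated)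
Conditions: Me3SiI (1.1 equiv), 2,6-di-tert-butyl-4-methylpyridine (0.2 equiv), CH2Cl2, −78 °C; 11 (1.3 equiv), ZnI2 (10 mol %), −78 → −40 °C; MeOH, i-Pr2NEt, −78 °C; n-Bu4NF (8 equiv), THF, −78 → 0 °C, Ar; AcOH
Reagents that add atoms: none
Why: Proposed new method: Me3SiI silylates the ynone oxygen and delivers iodide to the beta carbon C2, giving 12, whose central carbon C3 is the nucleophilic end of a silyl enol ether; ZnI2 ionises 11 to the prenyloxymethyl oxocarbenium ion, which C3 captures to form C3–C11 with release of Me3SiCl, leaving 13. Fluoride then removes the aryl silyl groups, and an ortho phenoxide of ring A adds to C2 and expels iodide, forming O1–C2. The closest known reactions are the beta-iodo Morita–Baylis–Hillman couplings of ynones with Me3SiI or MgI2 and aldehydes, the Lewis-acid alkoxymethylation of silyl enol ethers by chloromethyl ethers, and the base cyclisation of beta-halo-2'-hydroxychalcones to flavones; what is new is their combination in one flask with a chloromethyl ether as the electrophile. Ring C closes by 6-endo-trig addition–elimination, and because the adduct is an enolate free to rotate about C2–C3, both alkene isomers of 13 converge. No stereocentre is formed: 12 is a racemic axially chiral allene and the geometry of 13 is erased on closure. The step needs C- rather than O-attack on the electrophile, which is secured because oxygen is already silylated and only C3 carries enol ether pi density. It also needs 6-endo rather than 5-exo closure, which is secured by the iodide at C2, the only carbon where addition can be followed by loss of a leaving group. The symmetric ring A makes the two ortho oxygens equivalent, the hindered pyridine removes adventitious HI that would protonate 12, and the methanol/amine quench destroys surplus 11 before phenoxides appear.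

## Compound list

1 | 3,4-dihydroxybenzaldehyde | O=Cc1ccc(O)c(O)c1 | starting material
2 | 3,4-bis(tert-butyldimethylsilyloxy)benzaldehyde | O=Cc1ccc(O[Si](C)(C)C(C)(C)C)c(O[Si](C)(C)C(C)(C)C)c1 | intermediate
3 | 4-(2,2-dibromovinyl)-1,2-bis(tert-butyldimethylsilyloxy)benzene | BrC(Br)=Cc1ccc(O[Si](C)(C)C(C)(C)C)c(O[Si](C)(C)C(C)(C)C)c1 | intermediate
4 | 2,4,6-trihydroxybenzaldehyde | O=Cc1c(O)cc(O)cc1O | starting material
5 | 2,4,6-tris(tert-butyldimethylsilyloxy)benzaldehyde | O=Cc1c(O[Si](C)(C)C(C)(C)C)cc(O[Si](C)(C)C(C)(C)C)cc1O[Si](C)(C)C(C)(C)C | intermediate
6 | lithium [3,4-bis(tert-butyldimethylsilyloxy)phenyl]acetylide (not isolated) | [Li]C#Cc1ccc(O[Si](C)(C)C(C)(C)C)c(O[Si](C)(C)C(C)(C)C)c1 | intermediate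
7 | 3-[3,4-bis(tert-butyldimethylsilyloxy)phenyl]-1-[2,4,6-tris(tert-butyldimethylsilyloxy)phenyl]prop-2-yn-1-ol (racemic) | OC(C#Cc1ccc(O[Si](C)(C)C(C)(C)C)c(O[Si](C)(C)C(C)(C)C)c1)c1c(O[Si](C)(C)C(C)(C)C)cc(O[Si](C)(C)C(C)(C)C)cc1O[Si](C)(C)C(C)(C)C | intermediate
8 | 3-[3,4-bis(tert-butyldimethylsilyloxy)phenyl]-1-[2,4,6-tris(tert-butyldimethylsilyloxy)phenyl]prop-2-yn-1-one | O=C(C#Cc1ccc(O[Si](C)(C)C(C)(C)C)c(O[Si](C)(C)C(C)(C)C)c1)c1c(O[Si](C)(C)C(C)(C)C)cc(O[Si](C)(C)C(C)(C)C)cc1O[Si](C)(C)C(C)(C)C | intermediate
9 | prenyl alcohol (3-methylbut-2-en-1-ol) | CC(C)=CCO | starting material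
10 | bis(3-methylbut-2-enyloxy)methane | CC(C)=CCOCOCC=C(C)C | intermediate
11 | prenyl chloromethyl ether (1-(chloromethoxy)-3-methylbut-2-ene) | CC(C)=CCOCCl | intermediate
12 | 1-[3,4-bis(tert-butyldimethylsilyloxy)phenyl]-1-iodo-3-[2,4,6-tris(tert-butyldimethylsilyloxy)phenyl]-3-(trimethylsilyloxy)propa-1,2-diene (racemic allene, not isolated) | C[Si](C)(C)OC(=C=C(I)c1ccc(O[Si](C)(C)C(C)(C)C)c(O[Si](C)(C)C(C)(C)C)c1)c1c(O[Si](C)(C)C(C)(C)C)cc(O[Si](C)(C)C(C)(C)C)cc1O[Si](C)(C)C(C)(C)C | intermediate
13 | 3-[3,4-bis(tert-butyldimethylsilyloxy)phenyl]-3-iodo-2-[(3-methylbut-2-enyloxy)methyl]-1-[2,4,6-tris(tert-butyldimethylsilyloxy)phenyl]prop-2-en-1-one (mixture of alkene isomers, not isolated) | CC(C)=CCOCC(C(=O)c1c(O[Si](C)(C)C(C)(C)C)cc(O[Si](C)(C)C(C)(C)C)cc1O[Si](C)(C)C(C)(C)C)=C(I)c1ccc(O[Si](C)(C)C(C)(C)C)c(O[Si](C)(C)C(C)(C)C)c1 | intermediate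
14 | ophioglonol prenyl ether (2-(3,4-dihydroxyphenyl)-5,7-dihydroxy-3-[(3-methylbut-2-enyloxy)methyl]chromen-4-one) | CC(C)=CCOCc1c(-c2ccc(O)c(O)c2)oc2cc(O)cc(O)c2c1=O | target

## Step count and risk

Total step count: 8. Longest linear sequence: 5 steps (1 → 2 → 3 → 7 → 8 → 14, steps 1, 2, 4, 5 and 8).

Step 8 (key step, proposed new method).
- What may go wrong: heterolysis of the prenyl–oxygen bond, either in the oxocarbenium ion or in 13, under Me3SiI and ZnI2, because a prenyl cation is a good leaving fragment; this would mean prenyl transfer or loss of the side chain. Ionisation of the prenyl acetate carried along from step 7 by the small excess of Me3SiI would cause competing C-prenylation. Protonation of 12 by adventitious HI instead of alkylation would lead, after fluoride, to ring closure without C11. O-alkylation of the liberated phenoxides would occur if surplus 11 were not fully quenched.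
- Fallback, by known reaction types, from 8 to 14: ICl in CH2Cl2 at −78 °C should bring about 6-endo iodocyclisation of the ortho-silyloxyaryl ynone, with chloride removing the silyl group from the attacking oxygen. This gives 5,7-bis(tert-butyldimethylsilyloxy)-2-[3,4-bis(tert-butyldimethylsilyloxy)phenyl]-3-iodochromen-4-one F1. Iodine–magnesium exchange with i-PrMgCl·LiCl (THF, −40 °C) would give [5,7-bis(tert-butyldimethylsilyloxy)-2-[3,4-bis(tert-butyldimethylsilyloxy)phenyl]-4-oxochromen-3-yl]magnesium chloride F2. Alkylation of F2 with 11 would give 5,7-bis(tert-butyldimethylsilyloxy)-2-[3,4-bis(tert-butyldimethylsilyloxy)phenyl]-3-[(3-methylbut-2-enyloxy)methyl]chromen-4-one F3. n-Bu4NF in THF with an AcOH quench then rejoins the route at 14. The same two bonds are formed in separate, precedented operations, and the prenyl group never meets an iodosilane.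

Step 7.
- What may go wrong: ionisation of the prenyloxymethyl unit at the allylic C–O bond under Zn(OAc)2 catalysis, or acylation of the electron-rich alkene by AcCl, could erode the titre of a reagent that cannot be purified without hydrolysis.
- Fallback, from 10 to 13: 10 itself is added at −78 °C to the solution of 12 together with a further equivalent of Me3SiI. Cleavage of the formaldehyde acetal by the iodosilane should give 1-(iodomethoxy)-3-methylbut-2-ene F4 in the flask, alongside the trimethylsilyl ether of 9. F4 alkylates 12 at C3 with regeneration of Me3SiI, and the route is rejoined at 13. The chloro ether and the accompanying prenyl acetate are bypassed.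

Step 4.
- What may go wrong: migration of a silyl group from an ortho oxygen of ring A to the lithium alkoxide (a six-membered transition state, driven by the better phenoxide leaving group) if the mixture warms before protonation, and slow addition to a carbonyl flanked by two bulky silyloxy groups.
- Fallback, from 3 to 8: 3 is treated with n-BuLi (2 equiv, THF, −78 °C) and then water to give 4-ethynyl-1,2-bis(tert-butyldimethylsilyloxy)benzene F5. Separately, phloroglucinol A8 is mono-iodinated (I2, NaHCO3, aqueous THF) to 2-iodobenzene-1,3,5-triol F6 and silylated (TBSCl, imidazole, DMF) to 2-iodo-1,3,5-tris(tert-butyldimethylsilyloxy)benzene F7. A carbonylative Sonogashira coupling of F7 and F5 without CuI (PdCl2(PPh3)2, Et3N, carbon monoxide A6 at 1 atm, THF, rt) should give 8 directly, where the route is rejoined. No alkoxide is formed and step 5 is not needed; the detour also covers incomplete silylation in step 3, because 5 is not used.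

## Further compounds

F1 | step 8 | 5,7-bis(tert-butyldimethylsilyloxy)-2-[3,4-bis(tert-butyldimethylsilyloxy)phenyl]-3-iodochromen-4-one | O=c1c(I)c(-c2ccc(O[Si](C)(C)C(C)(C)C)c(O[Si](C)(C)C(C)(C)C)c2)oc2cc(O[Si](C)(C)C(C)(C)C)cc(O[Si](C)(C)C(C)(C)C)c12
F2 | step 8 | [5,7-bis(tert-butyldimethylsilyloxy)-2-[3,4-bis(tert-butyldimethylsilyloxy)phenyl]-4-oxochromen-3-yl]magnesium chloride | Cl[Mg]c1c(-c2ccc(O[Si](C)(C)C(C)(C)C)c(O[Si](C)(C)C(C)(C)C)c2)oc2cc(O[Si](C)(C)C(C)(C)C)cc(O[Si](C)(C)C(C)(C)C)c2c1=O
F3 | step 8 | 5,7-bis(tert-butyldimethylsilyloxy)-2-[3,4-bis(tert-butyldimethylsilyloxy)phenyl]-3-[(3-methylbut-2-enyloxy)methyl]chromen-4-one | CC(C)=CCOCc1c(-c2ccc(O[Si](C)(C)C(C)(C)C)c(O[Si](C)(C)C(C)(C)C)c2)oc2cc(O[Si](C)(C)C(C)(C)C)cc(O[Si](C)(C)C(C)(C)C)c2c1=O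
F4 | step 7 | 1-(iodomethoxy)-3-methylbut-2-ene | CC(C)=CCOCI
F5 | step 4 | 4-ethynyl-1,2-bis(tert-butyldimethylsilyloxy)benzene | C#Cc1ccc(O[Si](C)(C)C(C)(C)C)c(O[Si](C)(C)C(C)(C)C)c1
F6 | step 4 | 2-iodobenzene-1,3,5-triol | Oc1cc(O)c(I)c(O)c1
F7 | step 4 | 2-iodo-1,3,5-tris(tert-butyldimethylsilyloxy)benzene | CC(C)(C)[Si](C)(C)Oc1cc(O[Si](C)(C)C(C)(C)C)c(I)c(O[Si](C)(C)C(C)(C)C)c1
A1 | alternative 1 | 5,7-bis(tert-butyldimethylsilyloxy)chromen-4-one | O=c1ccoc2cc(O[Si](C)(C)C(C)(C)C)cc(O[Si](C)(C)C(C)(C)C)c12
A2 | alternative 1 | [3,4-bis(tert-butyldimethylsilyloxy)phenyl]magnesium bromide | Br[Mg]c1ccc(O[Si](C)(C)C(C)(C)C)c(O[Si](C)(C)C(C)(C)C)c1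
A3 | alternative 1 | trans-5,7-bis(tert-butyldimethylsilyloxy)-2-[3,4-bis(tert-butyldimethylsilyloxy)phenyl]-3-[(3-methylbut-2-enyloxy)methyl]chroman-4-one (racemic, one enantiomer drawn) | CC(C)=CCOC[C@@H]1C(=O)c2c(O[Si](C)(C)C(C)(C)C)cc(O[Si](C)(C)C(C)(C)C)cc2O[C@H]1c1ccc(O[Si](C)(C)C(C)(C)C)c(O[Si](C)(C)C(C)(C)C)c1
A4 | alternative 2 | 2-iodo-3,5-bis(triisopropylsilyloxy)phenol | Oc1cc(O[Si](C(C)C)(C(C)C)C(C)C)cc(O[Si](C(C)C)(C(C)C)C(C)C)c1I
A5 | alternative 2 | 4-ethynyl-1,2-bis(triisopropylsilyloxy)benzene | C#Cc1ccc(O[Si](C(C)C)(C(C)C)C(C)C)c(O[Si](C(C)C)(C(C)C)C(C)C)c1
A6 | alternative 2 | carbon monoxide | [C-]#[O+]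
A7 | alternative 2 | 5,7,3',4'-tetrakis(triisopropylsilyloxy)flavone | O=c1cc(-c2ccc(O[Si](C(C)C)(C(C)C)C(C)C)c(O[Si](C(C)C)(C(C)C)C(C)C)c2)oc2cc(O[Si](C(C)C)(C(C)C)C(C)C)cc(O[Si](C(C)C)(C(C)C)C(C)C)c12
A8 | alternative 3 | phloroglucinol (benzene-1,3,5-triol) | Oc1cc(O)cc(O)c1
A9 | alternative 3 | ethyl 3-(3,4-dimethoxyphenyl)-2-methyl-3-oxopropanoate (racemic) | CCOC(=O)C(C)C(=O)c1ccc(OC)c(OC)c1
A10 | alternative 3 | 5,7-dihydroxy-3',4'-dimethoxy-3-methylflavone | Cc1c(-c2ccc(OC)c(OC)c2)oc2cc(O)cc(O)c2c1=O
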